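Q is a product that does not keep: in the south-east run it reads 40% at 8.00 min and 28% at 20.0 min, while G falls from 10% to 1%.

| flask | G | J | remark | time |
|---|---|---|---|---|
| north-west | 0.34 M | 4.1 mol% | run made earlier |  |
| west | 0.23 M | 4.1 mol% | run made earlier |  |
| south-east | 0.51 M | 4.1 mol% | run made earlier |  |
| south-west | 0.34 M | 8.2 mol% | run made earlier |  |
| larch | 0.34 M (fed, over 15.0 min) | 4.1 mol% | all but G at the start; G goes in evenly over 15.0 min, the run ends at 30 min | 30 min |
| oak | 0.34 M | 4.1 mol% | one stirred flow tank at steady state, fed with the mixture as stated, mean residence time 30 min |  |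
| ash | 0.34 M | 4.1 mol% | everything together in a closed stirred flask, run for 30 min | 30 min |

| run | time / min | Q / % | G / % |
|---|---|---|---|
| north-west | 2.50 | 13 | 80 |
| north-west | 6.00 | 30 | 42 |
| north-west | 12.0 | 38 | 9 |
| north-west | 20.0 | 32 | 2 |
| west | 1.33 | 4 | 98 |
| west | 3.00 | 12 | 88 |
| west | 8.00 | 27 | 49 |
| west | 20.0 | 32 | 8 |
| south-east | 1.33 | 8 | 88 |
| south-east | 3.00 | 26 | 59 |
| south-east | 8.00 | 40 | 10 |
| south-east | 20.0 | 28 | 1 |
| south-west | 5.00 | 41 | 32 |
| south-west | 10.0 | 44 | 3 |
| south-west | 15.0 | 42 | 0 |
| south-west | 20.0 | 33 | 0 |

(readings scatter by 1.5 percentage points)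

- the stated concentrations are those of everything mixed, before any reaction; amounts are the same in each set-up
- the feed brings no volume worth counting
- the earlier runs were made in a closed, stirred flask

- the set-up with the highest amount of Q at the outlet or at the end, in percent of the G put in ("none" if the first two lie within 2 percentage points) (larch / oak / ash / none)
- amount of Q at the outlet or at the end, in percent of the G put in, larch
- amount of Q at the outlet or at the end, in percent of the G put in, oak
- amount of Q at the outlet or at the end, in percent of the G put in, ash

Solve the two ends apart and join them. At the late end, the south-east readings give a pseudo-first-order loss of Q of 0.0297 min⁻¹. At the early end, G in the north-west run reads 42% at 6.00 min, so take that as the birth of a typical Q. In ash that Q waits 24.0 min, so 0.713 is the ageing number N, the loss constant times the wait of a typical Q. Q at the end is then S·exp(−N), and the north-west reading at 20.0 min gives S, the apparent selectivity, as 48.5%.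

Test it on the west run, where G reads 49% at 8.00 min: N gives 34.0% at 20.0 min, and the reading is 32%.

My reckoning follows. Ash gets 23.8%. Larch delays the typical G by 7.50 min, so 0.490 gives 29.7%. The north-west G falls at 0.257 min⁻¹, so I reckon a conversion of 88.5% for oak; with its spread of waits, oak takes S/(1+N) of that at N = 0.892, which gives 22.7%. So my reckoning puts larch highest.

The forecast named larch, with 29% for larch, 23% for oak and 23% for ash, reasoning: “G is consumed later, with a mean age of about 16 min at the end, against 24 min in batch”.

The flask gives larch: 30.2% for larch, 24.0% for oak, 25.1% for ash.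

    G + Q → L (k = 0.00807 M⁻¹ s⁻¹)
    G + J → X + Q (k = 0.0132 M⁻¹ s⁻¹)
    Q ⇌ E (K = 2.04, k = 9.22 × 10⁻⁴ s⁻¹)
    G + X → Q + X, rate k4*[X]*[G] (k = 0.276 M⁻¹ s⁻¹)

In ash, at the charged G, Q has a half-life of 4.2 min by G + Q into L, shorter than the 13 min of the forward step Q into E, and short against 30 min. The step into E runs both ways, with K3 = 2.04, and larch at 300 min, where N is 8.52 and exp(−N) leaves 0.00967%, holds 19.7%.

(Readings and results come from a simulation with constants of no real substance, noise included.)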